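**Retrosynthetic overview**
- The aryl–pyranone bond (ring C carbon C2 to the ipso carbon of the 3,4,5-trimethoxyphenyl ring B) is cut last, giving 5-hydroxy-7-methoxychroman-4-one and commercial 3,4,5-trimethoxyphenylboronic acid. Both are joined in one pot by aerobic Pd(II) dehydrogenation followed by an oxidative boron-Heck reaction.
- Enabling feature: the O1–C2H2–C3H2–C4=O unit of ring C. Dehydrogenation turns it into the vinylogous ester O1–C2H=C3H–C4=O, whose only β C–H is at C2. The C4 carbonyl makes the C3–Pd intermediate an enolate that can change face and β-eliminate.
- The 5-OH is hydrogen-bonded to C4=O, so it needs no protecting group, and the same hydrogen bond allows selective 7-O-methylation of 5,7-dihydroxychroman-4-one.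
- Ring order: ring A comes from phloroglucinol, ring C is closed in step 1 (Friedel–Crafts acylation with 3-chloropropanoic acid, then phenoxide closure), and ring B is attached intact in the last step.

Key step: step 3

Remark: the target is a planar, achiral flavone with no stereocentre, so the SMILES defines one compound and no stereocontrol is needed.

**Step 1**
Reactants: 1 phloroglucinol (benzene-1,3,5-triol); 2 3-chloropropanoic acid
Product: 4 5,7-dihydroxychroman-4-one, via 3-chloro-1-(2,4,6-trihydroxyphenyl)propan-1-one 3 (not isolated)
Conditions: TfOH (3 equiv), 80 °C; aqueous quench and extraction, crude 3 carried on; then 2 M aq NaOH, 0 °C → rt; H2SO4 to pH 2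
Reagents that add atoms: none
Why: Friedel–Crafts acylation of the threefold-symmetric triol in superacid should stop at the monoketone (the acyl group deactivates the ring), and an ortho-phenoxide then closes ring C by intramolecular Williamson etherification (6-exo-tet chloride displacement, or E1cB elimination and 6-endo-trig oxa-Michael addition), both ortho-OH groups giving the same product.

**Step 2**
Reactants: 4 5,7-dihydroxychroman-4-one
Product: 5 5-hydroxy-7-methoxychroman-4-one
Conditions: Me2SO4 (1.05 equiv), K2CO3 (1.1 equiv), acetone, reflux
Reagents that add atoms: dimethyl sulfate COS(=O)(=O)OC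
Why: Williamson O-methylation should be selective for the more acidic, unhindered 7-OH para to the ketone, because the 5-OH is held in a six-membered hydrogen bond to C4=O.

**Step 3**
Reactants: 5 5-hydroxy-7-methoxychroman-4-one; 6 3,4,5-trimethoxyphenylboronic acid
Product: 8 corymbosin (5-hydroxy-7-methoxy-2-(3,4,5-trimethoxyphenyl)-4H-chromen-4-one), via 5-hydroxy-7-methoxy-4H-chromen-4-one 7 (not isolated)
Conditions: Pd(TFA)2 (15 mol%), 5-nitro-1,10-phenanthroline (20 mol%), O2 (1 atm), DMSO, 100 °C; then 6 (2.5 equiv) added to the same pot, O2, 100 °C
Reagents that add atoms: none
Why: Pd(II) palladates the ketone of 5 at C3 through its enolate, and syn β-hydride elimination of a C2–H gives chromone 7 (Saegusa-type aerobic α,β-dehydrogenation of a cyclic ketone), with O2 returning Pd–H/Pd(0) to Pd(II). Base-free transmetalation of 6 and migratory insertion of C2=C3 then put the aryl group on C2 and palladium on C3, and the C4 carbonyl lets this C3–Pd enolate pass through its O-bound form to the face syn to C2–H, so that β-hydride elimination restores C2=C3 (oxidative boron-Heck reaction). The closest known reaction type is the one-pot Pd(II)-catalysed dehydrogenation/oxidative boron-Heck sequence of chroman-4-ones to flavones. No ring is closed and no stereocentre is created. The step needs regioselectivity for C2 over C3, secured by the polarisation of the O1–C2=C3–C4=O vinylogous ester (aryl to the β-carbon, palladium to the enolate carbon), and mono-arylation, secured because the product has no C2–H left. The 5-OH is expected to survive because its hydrogen bond to C4=O lowers its reactivity toward oxidation and palladation, and the excess of 6 allows for oxidative homocoupling.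

**Compound list**
1 | phloroglucinol (benzene-1,3,5-triol) | Oc1cc(O)cc(O)c1 | starting material
2 | 3-chloropropanoic acid | OC(=O)CCCl | starting material
3 | 3-chloro-1-(2,4,6-trihydroxyphenyl)propan-1-one | O=C(CCCl)c1c(O)cc(O)cc1O | intermediate
4 | 5,7-dihydroxychroman-4-one | O=C1CCOc2cc(O)cc(O)c12 | intermediate
5 | 5-hydroxy-7-methoxychroman-4-one | COc1cc(O)c2C(=O)CCOc2c1 | intermediate
6 | 3,4,5-trimethoxyphenylboronic acid | COc1cc(B(O)O)cc(OC)c1OC | starting material
7 | 5-hydroxy-7-methoxy-4H-chromen-4-one | COc1cc(O)c2c(=O)ccoc2c1 | intermediate
8 | corymbosin, 5-hydroxy-7-methoxy-2-(3,4,5-trimethoxyphenyl)-4H-chromen-4-one | COc1cc(O)c2c(=O)cc(-c3cc(OC)c(OC)c(OC)c3)oc2c1 | target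

**Step count and risks**
Total step count: 3. Longest linear sequence: 3 steps (1 → 4 → 5 → 8); the coupling partner 6 is commercial.

Steps most likely to fail:

Step 3. The peri-hydroxy ketone may bind and slow the catalyst, the C3–Pd enolate may be protonated before β-hydride elimination so that the sequence stalls at the dihydro level, and oxidative homocoupling or protodeboronation of the electron-rich boronic acid may outrun insertion. The fallback sets out from 5 and separates the three events. Aerobic Pd(II) dehydrogenation alone (Pd(TFA)2, DMSO, AcOH, O2, 80 °C) should give 7, which is isolated this time. Redox-neutral Pd(II)-catalysed conjugate addition of 6 (Pd(TFA)2, 2,2'-bipyridine, NH4PF6, H2O, ClCH2CH2Cl, 60 °C, no oxidant) should form the same C2–aryl bond and give racemic 5-hydroxy-7-methoxy-2-(3,4,5-trimethoxyphenyl)chroman-4-one F1. Dehydrogenation with DDQ (dioxane, reflux) removes the C2 stereocentre and comes back to the route at 8.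

Step 2. Site selectivity may be lost through over-methylation at the chelated 5-OH or C-methylation at C6/C8, and base may open ring C by retro-oxa-Michael reaction. The fallback sets out from 4 and reverses the logic. Exhaustive methylation (excess Me2SO4, K2CO3, acetone, prolonged reflux) should give 5,7-dimethoxychroman-4-one F2. BCl3 (CH2Cl2, −78 → 0 °C) should then coordinate C4=O and cleave only the adjacent peri 5-OMe, coming back to the route at 5.

Step 1. Acylation in superacid may be incomplete or multiple, and the chloroketone may oligomerise through its vinyl ketone during basic closure. The fallback sets out from 1 and uses a Houben–Hoesch reaction with 3-chloropropanenitrile (ZnCl2, HCl gas, Et2O, 0 °C). The precipitating 3-chloro-1-(2,4,6-trihydroxyphenyl)propan-1-iminium chloride F3 cannot react a second time because the iminium group deactivates the ring. Hydrolysis (H2O, warm) should give 3, where the fallback comes back to the route, and the NaOH closure then leads to 4.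

**Further compounds**
F1 | step 3 | racemic 5-hydroxy-7-methoxy-2-(3,4,5-trimethoxyphenyl)chroman-4-one | COc1cc(O)c2C(=O)CC(Oc2c1)c1cc(OC)c(OC)c(OC)c1
F2 | step 2 | 5,7-dimethoxychroman-4-one | COc1cc(OC)c2C(=O)CCOc2c1
F3 | step 1 | 3-chloro-1-(2,4,6-trihydroxyphenyl)propan-1-iminium chloride | [NH2+]=C(CCCl)c1c(O)cc(O)cc1O.[Cl-]
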